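**Retrosynthetic overview**

1. Labels and feature: ring A is the catechol ring with the propenoate (C7=C8–C9) at C1, the acrylate carbon Cα at C2 and hydroxyls O3 and O4 at C3 and C4; ring B is the catechol ring on Cβ; C9' is the carboxyl carbon on Cα. Cα carries C9' and sits on C2 next to C3–O3H, so C9' and O3 can close a five-membered ring, and Cα(C9')=Cβ(H)(ring B) is the syn adduct of H and an O3-tethered carbonyl across a ring A–C≡C–ring B alkyne.
2. Salvianolic acid E ⇐ acidolysis of three catechol acetonides, one MOM ether and two tert-butyl esters ⇐ C9'–O ester made by alkoxide opening of the O3–C9' aryl ester of an (E)-3-arylidenebenzofuran-2-one with protected danshensu.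
3. Lactone ⇐ Cα–C9' and C9'–O3 by palladium-catalysed cyclocarbonylation (CO) of the 2-alkynylphenol that already carries the danshensu propenoate.
4. 2-Alkynylphenol ⇐ Sonogashira coupling (C2–C≡C) of the O3-acetyl, O4-MOM bromoaldehyde from 2-bromoisovanillin with the ring B alkyne from protocatechualdehyde, then Horner–Wadsworth–Emmons olefination (C7=C8) with the phosphonoacetate of protected (R)-danshensu, then deacetylation.
5. Ring order: all four benzene rings come from the starting materials; the only ring made is the temporary lactone (step 13), opened again in step 14.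

Key step: step 13

Assumption: (R)-danshensu is used as the free acid; if only its sodium salt is at hand it is acidified and extracted first, which does not touch the stereocentre.

**Route**

Step 1
Reactants: 1 (R)-danshensu
Product: 2 (5R)-5-[(2,2-dimethyl-1,3-benzodioxol-5-yl)methyl]-2,2-dimethyl-1,3-dioxolan-4-one
Conditions: Me2C(OMe)2, TsOH·H2O (cat.), benzene, reflux through 4 Å MS (Soxhlet)
Reagents that add atoms: 2,2-dimethoxypropane, COC(C)(C)OC
Why: Acid-catalysed transketalisation with removal of methanol should close both the catechol acetonide and the 1,3-dioxolan-4-one of the α-hydroxy acid, and since no bond at the stereocentre is broken the R configuration is kept.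

Step 2
Reactants: 2 dioxolanone acetonide
Product: 3 (2R)-3-(2,2-dimethyl-1,3-benzodioxol-5-yl)-2-hydroxypropanoic acid
Conditions: LiOH (2.2 equiv), THF/H2O, 0 °C; then 1 M HCl to pH 3, 0 °C
Reagents that add atoms: lithium hydroxide, [Li+].[OH-]
Why: Saponification of the acylal-type dioxolanone carbonyl is fast at 0 °C and releases acetone, the catechol acetonide is inert to base and to a brief cold acidification, and hydroxide attacks the carbonyl and not the stereocentre.

Step 3
Reactants: 3 acetonide hydroxy acid
Product: 4 tert-butyl (2R)-3-(2,2-dimethyl-1,3-benzodioxol-5-yl)-2-hydroxypropanoate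
Conditions: Cl3CC(=NH)OtBu (2 equiv), CH2Cl2/cyclohexane, rt
Reagents that add atoms: tert-butyl 2,2,2-trichloroacetimidate, CC(C)(C)OC(=N)C(Cl)(Cl)Cl
Why: The carboxylic acid itself protonates the imidate and captures the tert-butyl cation (acid-selective tert-butyl esterification), whereas the secondary alcohol would need a Lewis acid to react.

Step 4
Reactants: 4 protected danshensu alcohol; 5 diethylphosphonoacetic acid
Product: 6 tert-butyl (2R)-2-{[2-(diethoxyphosphoryl)acetyl]oxy}-3-(2,2-dimethyl-1,3-benzodioxol-5-yl)propanoate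
Conditions: DCC, DMAP (cat.), CH2Cl2, 0 °C → rt
Reagents that add atoms: none
Why: Steglich esterification acylates only the oxygen of the secondary alcohol, so the stereocentre is untouched.

Step 5
Reactants: 7 3,4-dihydroxybenzaldehyde (protocatechualdehyde)
Product: 8 2,2-dimethyl-1,3-benzodioxole-5-carbaldehyde
Conditions: Me2C(OMe)2, TsOH·H2O (cat.), benzene, reflux through 4 Å MS (Soxhlet); dilute aqueous acid work-up
Reagents that add atoms: 2,2-dimethoxypropane, COC(C)(C)OC
Why: Catechol ketalisation by transketalisation is driven by trapping methanol, and any dimethyl acetal formed at the aldehyde is returned to the aldehyde by the mild aqueous work-up that leaves the aryl ketal intact.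

Step 6
Reactants: 8 acetonide aldehyde
Product: 9 5-ethynyl-2,2-dimethyl-1,3-benzodioxole
Conditions: MeC(O)C(N2)P(O)(OMe)2, K2CO3, MeOH, 0 °C → rt
Reagents that add atoms: dimethyl (1-diazo-2-oxopropyl)phosphonate, COP(=O)(OC)C(=[N+]=[N-])C(C)=O
Why: Seyferth–Gilbert homologation with the Ohira–Bestmann reagent, in which methanolysis releases the diazomethylphosphonate anion that adds to the non-enolisable aryl aldehyde and, after loss of dimethyl phosphate and N2, gives the terminal alkyne under conditions the ketal tolerates.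

Step 7
Reactants: 10 2-bromo-3-hydroxy-4-methoxybenzaldehyde (2-bromoisovanillin)
Product: 11 2-bromo-3,4-dihydroxybenzaldehyde
Conditions: BBr3 (2.5 equiv), CH2Cl2, −78 °C → rt; H2O
Reagents that add atoms: none
Why: Lewis acid demethylation of the aryl methyl ether with BBr3 is a standard way to the catechol and leaves the aryl bromide and the aldehyde in place.

Step 8
Reactants: 11 2-bromo-3,4-dihydroxybenzaldehyde
Product: 12 2-bromo-3-hydroxy-4-(methoxymethoxy)benzaldehyde
Conditions: MOMCl (1.05 equiv), K2CO3 (1.1 equiv), acetone, 0 °C → rt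
Reagents that add atoms: chloromethyl methyl ether, COCCl
Why: O4–H, para to the formyl group, is the more acidic phenol and O3–H is flanked by bromine, so one equivalent of weak base and MOMCl should alkylate O4 selectively (regioselective O-alkylation as known for protocatechualdehyde).

Step 9
Reactants: 12 O4-MOM bromophenol
Product: 13 2-bromo-3-formyl-6-(methoxymethoxy)phenyl acetate
Conditions: Ac2O, pyridine, DMAP (cat.), 0 °C → rt
Reagents that add atoms: acetic anhydride, CC(=O)OC(C)=O
Why: DMAP-catalysed acetylation of the remaining hindered phenol masks O3 so that the later cross-coupling cannot close a benzofuran.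

Step 10
Reactants: 13 aryl bromide; 9 ring B alkyne
Product: 14 2-[(2,2-dimethyl-1,3-benzodioxol-5-yl)ethynyl]-3-formyl-6-(methoxymethoxy)phenyl acetate
Conditions: PdCl2(PPh3)2 (5 mol %), CuI (5 mol %), Et3N, DMF, 60 °C, degassed
Reagents that add atoms: none
Why: Sonogashira coupling, in which oxidative addition into the C2–Br bond is helped by the ortho formyl group and the O3 acetate blocks the 5-endo cyclisation that free 2-halophenols undergo under Pd/Cu.

Step 11
Reactants: 14 alkynyl aldehyde; 6 danshensu phosphonoacetate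
Product: 15 tert-butyl (2R)-2-{[(2E)-3-{3-acetoxy-2-[(2,2-dimethyl-1,3-benzodioxol-5-yl)ethynyl]-4-(methoxymethoxy)phenyl}prop-2-enoyl]oxy}-3-(2,2-dimethyl-1,3-benzodioxol-5-yl)propanoate
Conditions: LiCl, iPr2NEt, MeCN, rt
Reagents that add atoms: none
Why: Horner–Wadsworth–Emmons olefination under the mild LiCl/amine conditions should give the (E)-cinnamate from the aryl aldehyde without cleaving the aryl acetate or epimerising the α-acyloxy ester.

Step 12
Reactants: 15 O3-acetyl alkynyl cinnamate
Product: 16 tert-butyl (2R)-3-(2,2-dimethyl-1,3-benzodioxol-5-yl)-2-{[(2E)-3-{2-[(2,2-dimethyl-1,3-benzodioxol-5-yl)ethynyl]-3-hydroxy-4-(methoxymethoxy)phenyl}prop-2-enoyl]oxy}propanoate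
Conditions: pyrrolidine (2 equiv), CH2Cl2, 0 °C
Reagents that add atoms: none
Why: Aminolysis by a secondary amine cleaves the activated aryl acetate far faster than the alkyl cinnamate or the tert-butyl ester, and without Cu, Pd or strong base the free 2-alkynylphenol should not cyclise.

Step 13
Reactants: 16 2-alkynylphenol
Product: 17 tert-butyl (2R)-3-(2,2-dimethyl-1,3-benzodioxol-5-yl)-2-{[(2E)-3-{(3E)-3-[(2,2-dimethyl-1,3-benzodioxol-5-yl)methylidene]-7-(methoxymethoxy)-2-oxo-2,3-dihydro-1-benzofuran-4-yl}prop-2-enoyl]oxy}propanoate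
Conditions: Pd(OAc)2 (5 mol %), 1,4-bis(diphenylphosphino)butane (10 mol %), CO (20 bar), toluene, 90 °C, dark
Reagents that add atoms: carbon monoxide, [C-]#[O+]
Why: Pd(OAc)2 is reduced by the phosphine and CO to zerovalent palladium, which with the phenol O3–H (and the acetic acid released) gives a palladium hydride; either CO inserts into the Pd–O3 bond and the aryloxycarbonyl–palladium adds syn across Cα≡Cβ, or Pd–H adds syn with palladium on Cα beside O3, CO inserts and O3 captures the acyl group, and in both cases Cα–C9' and C9'–O3 are formed and zerovalent palladium is returned. The closest known reaction type is the palladium-catalysed cyclocarbonylation (intramolecular hydroalkoxycarbonylation) of alkynols and 2-alkynylphenols to α-alkylidene lactones. The five-membered lactone ring (O3, C3, C2, Cα, C9') closes in the 5-exo-dig mode in the first path, Cβ staying outside the ring, and by 5-exo-trig acyl capture in the second. No stereocentre is formed and the R centre is remote and untouched; the alkene geometry follows from syn delivery of C9' and H, which leaves ring B cis to ring A (E). The step needs regioselectivity (C9' on Cα), which the tether O3–C3–C2 enforces because only Cα can be reached in a five-membered ring, and chemoselectivity against 5-endo-dig hydroalkoxylation to the 2-arylbenzofuran, which the absence of base and copper and the weakly acidic, phosphine-ligated zerovalent palladium under CO should secure. The conjugated 1,2-disubstituted cinnamate alkene is a poor partner for Pd–H and is expected to stay intact.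

Step 14
Reactants: 17 aryl lactone; 4 protected danshensu alcohol
Product: 18 protected salvianolic acid E: the (E)-acrylate with Cα on C2 of ring A, ring B (acetonide) on Cβ cis to ring A, C9' esterified with the (R)-oxygen of 4, O3–H free, O4 as MOM ether, the (E)-propenoate at C1 esterified with the second protected (R)-danshensu tert-butyl ester
Conditions: 4 (1.5 equiv), NaN(SiMe3)2 (1.4 equiv), THF, −78 °C; then 17, −78 → −20 °C; AcOH quench at −20 °C
Reagents that add atoms: none
Why: Transesterification of a strained aryl lactone by a sodium alkoxide, in which attack at C9' is driven by release of the more stable phenoxide O3 and of the strain between ring B and the C1 side chain, the tert-butyl esters are inert, exchange at the cinnamate ester would be degenerate because the same alkoxide is its alcohol part, and the stereocentre of 4 is not involved.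

Step 15
Reactants: 18 protected salvianolic acid E
Product: 19 salvianolic acid E
Conditions: TFA/H2O/anisole (90:5:5), 0 °C → rt, Ar; reversed-phase HPLC (C18, MeCN/H2O, 0.1 % HCO2H)
Reagents that add atoms: none
Why: Acidolysis should remove the three catechol acetonides, the MOM ether and both tert-butyl esters in one operation at or below room temperature, conditions the aryl acrylate and α-acyloxy esters tolerate, with water and anisole trapping the tert-butyl and methoxymethyl cations.

**Compound list**

1 | (R)-danshensu, (2R)-3-(3,4-dihydroxyphenyl)-2-hydroxypropanoic acid | O[C@H](Cc1ccc(O)c(O)c1)C(=O)O | starting material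
2 | (5R)-5-[(2,2-dimethyl-1,3-benzodioxol-5-yl)methyl]-2,2-dimethyl-1,3-dioxolan-4-one | CC1(C)O[C@H](Cc2ccc3OC(C)(C)Oc3c2)C(=O)O1 | intermediate
3 | (2R)-3-(2,2-dimethyl-1,3-benzodioxol-5-yl)-2-hydroxypropanoic acid | O[C@H](Cc1ccc2OC(C)(C)Oc2c1)C(=O)O | intermediate
4 | tert-butyl (2R)-3-(2,2-dimethyl-1,3-benzodioxol-5-yl)-2-hydroxypropanoate | O[C@H](Cc1ccc2OC(C)(C)Oc2c1)C(=O)OC(C)(C)C | intermediate
5 | diethylphosphonoacetic acid | CCOP(=O)(CC(=O)O)OCC | starting material
6 | tert-butyl (2R)-2-{[2-(diethoxyphosphoryl)acetyl]oxy}-3-(2,2-dimethyl-1,3-benzodioxol-5-yl)propanoate | CCOP(=O)(OCC)CC(=O)O[C@H](Cc1ccc2OC(C)(C)Oc2c1)C(=O)OC(C)(C)C | intermediate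
7 | 3,4-dihydroxybenzaldehyde | O=Cc1ccc(O)c(O)c1 | starting material
8 | 2,2-dimethyl-1,3-benzodioxole-5-carbaldehyde | O=Cc1ccc2OC(C)(C)Oc2c1 | intermediate
9 | 5-ethynyl-2,2-dimethyl-1,3-benzodioxole | C#Cc1ccc2OC(C)(C)Oc2c1 | intermediate
10 | 2-bromo-3-hydroxy-4-methoxybenzaldehyde | O=Cc1ccc(OC)c(O)c1Br | starting material
11 | 2-bromo-3,4-dihydroxybenzaldehyde | O=Cc1ccc(O)c(O)c1Br | intermediate
12 | 2-bromo-3-hydroxy-4-(methoxymethoxy)benzaldehyde | O=Cc1ccc(OCOC)c(O)c1Br | intermediate
13 | 2-bromo-3-formyl-6-(methoxymethoxy)phenyl acetate | O=Cc1ccc(OCOC)c(OC(C)=O)c1Br | intermediate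
14 | 2-[(2,2-dimethyl-1,3-benzodioxol-5-yl)ethynyl]-3-formyl-6-(methoxymethoxy)phenyl acetate | O=Cc1ccc(OCOC)c(OC(C)=O)c1C#Cc1ccc2OC(C)(C)Oc2c1 | intermediate
15 | O3-acetyl (E)-cinnamate of protected danshensu (name as in step 11) | O=C(/C=C/c1ccc(OCOC)c(OC(C)=O)c1C#Cc1ccc2OC(C)(C)Oc2c1)O[C@H](Cc1ccc2OC(C)(C)Oc2c1)C(=O)OC(C)(C)C | intermediate
16 | 2-alkynylphenol (name as in step 12) | O=C(/C=C/c1ccc(OCOC)c(O)c1C#Cc1ccc2OC(C)(C)Oc2c1)O[C@H](Cc1ccc2OC(C)(C)Oc2c1)C(=O)OC(C)(C)C | intermediate
17 | (E)-3-arylidenebenzofuran-2-one lactone (name as in step 13) | O=C(/C=C/c1ccc(OCOC)c2OC(=O)/C(=C/c3ccc4OC(C)(C)Oc4c3)c12)O[C@H](Cc1ccc2OC(C)(C)Oc2c1)C(=O)OC(C)(C)C | intermediate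
18 | protected salvianolic acid E (O4-MOM, three acetonides, two tert-butyl esters, O3–H free) | O=C(/C=C/c1ccc(OCOC)c(O)c1/C(=C\c1ccc2OC(C)(C)Oc2c1)C(=O)O[C@H](Cc1ccc2OC(C)(C)Oc2c1)C(=O)OC(C)(C)C)O[C@H](Cc1ccc2OC(C)(C)Oc2c1)C(=O)OC(C)(C)C | intermediate
19 | salvianolic acid E | O=C(/C=C/c1ccc(O)c(O)c1/C(=C\c1ccc(O)c(O)c1)C(=O)O[C@H](Cc1ccc(O)c(O)c1)C(=O)O)O[C@H](Cc1ccc(O)c(O)c1)C(=O)O | target

**Step count**

Total: 15 steps. Longest linear sequence: 9 steps (steps 7–15 from 10; equally steps 1–4 and 11–15 from 1).

**Steps most likely to fail**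

Step 13. The alkynylphenol may cycloisomerise 5-endo-dig to the 2-arylbenzofuran faster than it takes up CO, carbonylation may be slow at the doubly ortho-flanked alkyne, and the crowded E-arylidene may isomerise to the Z isomer once formed. Fallback, from 15 back to 17, building the same two bonds stepwise through a vinyl halide: palladium-catalysed hydrostannation of 15 (Bu3SnH, PdCl2(PPh3)2 cat., THF, rt) should put tin on the alkyne carbon next to the ortho-substituted ring A with syn hydrogen on Cβ (the known ortho-directing effect for diarylalkynes), giving the (E)-α-stannyl stilbene F1. Iododestannylation (I2, CH2Cl2, 0 °C) with retention would give the vinyl iodide F2. Pyrrolidine (CH2Cl2, 0 °C) would free O3 to give the iodo phenol F3. Carbonylative lactonisation (PdCl2(PPh3)2, CO 1 atm, Et3N, THF, 50 °C) then closes C9'–Cα and C9'–O3 with retention of geometry to 17.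

Step 14. The alkoxide may add reversibly to the arylidene and erode the E geometry, the opening may revert on work-up with loss of the alkoxide, or excess base may epimerise the α-acyloxy ester centres. Fallback, from 17 and 4 back to 18, forming the hindered ester by O-alkylation of the carboxylate instead of acyl transfer: LiOH (1.05 equiv, THF/H2O, 0 °C) should open only the aryl lactone to the seco acid F4, kept as its lithium carboxylate without acidification. Separately, 4 is converted with inversion (CBr4, PPh3, CH2Cl2, 0 °C, Appel reaction) into tert-butyl (2S)-2-bromo-3-(2,2-dimethyl-1,3-benzodioxol-5-yl)propanoate F5. SN2 alkylation of the carboxylate of F4 with F5 (DMF, rt) inverts again and should give the R ester 18; the neutral phenol O3–H is not alkylated.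

Step 15. In strong acid O3 may re-close the lactone with loss of the danshensu unit or add to Cβ (oxa-Michael), and tert-butyl or methoxymethyl cations may alkylate the catechol rings. Fallback, from 18 back to 19, with O3 blocked during acidolysis: acetylation (Ac2O, pyridine, DMAP cat., 0 °C) would give the O3-acetate F6. The same TFA/H2O/anisole treatment would then give 3-O-acetyl salvianolic acid E F7 (acetyl migration to O4 would be harmless). Selective aminolysis of the aryl acetate (N2H4·AcOH, DMF/MeOH, 0 °C, Ar) should release 19 without touching the alkyl esters.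

**Further compounds**

F1 | step 13 | (E)-α-tributylstannyl stilbene from 15 (Sn on Cα, H on Cβ, rings A and B cis, O3 acetate) | O=C(/C=C/c1ccc(OCOC)c(OC(C)=O)c1/C(=C\c1ccc2OC(C)(C)Oc2c1)[Sn](CCCC)(CCCC)CCCC)O[C@H](Cc1ccc2OC(C)(C)Oc2c1)C(=O)OC(C)(C)C
F2 | step 13 | vinyl iodide (I on Cα, rings A and B cis, O3 acetate) | O=C(/C=C/c1ccc(OCOC)c(OC(C)=O)c1/C(=C\c1ccc2OC(C)(C)Oc2c1)I)O[C@H](Cc1ccc2OC(C)(C)Oc2c1)C(=O)OC(C)(C)C
F3 | step 13 | iodo phenol (I on Cα, O3–H free) | O=C(/C=C/c1ccc(OCOC)c(O)c1/C(=C\c1ccc2OC(C)(C)Oc2c1)I)O[C@H](Cc1ccc2OC(C)(C)Oc2c1)C(=O)OC(C)(C)C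
F4 | step 14 | seco acid of lactone 17 (C9' carboxylic acid, O3–H free) | O=C(/C=C/c1ccc(OCOC)c(O)c1/C(=C\c1ccc2OC(C)(C)Oc2c1)C(=O)O)O[C@H](Cc1ccc2OC(C)(C)Oc2c1)C(=O)OC(C)(C)C
F5 | step 14 | tert-butyl (2S)-2-bromo-3-(2,2-dimethyl-1,3-benzodioxol-5-yl)propanoate | Br[C@@H](Cc1ccc2OC(C)(C)Oc2c1)C(=O)OC(C)(C)C
F6 | step 15 | O3-acetate of 18 | O=C(/C=C/c1ccc(OCOC)c(OC(C)=O)c1/C(=C\c1ccc2OC(C)(C)Oc2c1)C(=O)O[C@H](Cc1ccc2OC(C)(C)Oc2c1)C(=O)OC(C)(C)C)O[C@H](Cc1ccc2OC(C)(C)Oc2c1)C(=O)OC(C)(C)C
F7 | step 15 | 3-O-acetyl salvianolic acid E | O=C(/C=C/c1ccc(O)c(OC(C)=O)c1/C(=C\c1ccc(O)c(O)c1)C(=O)O[C@H](Cc1ccc(O)c(O)c1)C(=O)O)O[C@H](Cc1ccc(O)c(O)c1)C(=O)O
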